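**Plan**
- Retrosynthesis: the target is cut first at the bond from the guaiacyl carbon of ring B to oxolane C2, then at C3–CH2O, then at the exocyclic carbinol–C4 bond. This leaves vanillin, methyl 4-oxobutanoate, a C1 electrophile and a guaiacyl boron reagent.
- Forward: an enamine aldol joins the carbinol carbon to the future C4; reduction and lactonisation close the only ring that is built (a γ-lactone that becomes the oxolane); the CH2O carbon is added by enolate alkylation; the lactone carbonyl is taken down to an anomeric acetate; ring B is attached there; two deprotections finish.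
- Stereochemistry: the carbinol carbon and C4 come from D-proline (anti aldol), C3 from alkylation trans to the C4 side chain, C2 from arylation trans to the C3 substituent.
- Enabling feature: oxolane C2 sits between ring oxygen O1 and the substituted C3, so as an acetate it ionises to an O1-stabilised cation. The free para hydroxyl of ring B makes the new benzylic C2–O1 bond reversible, so the all-trans oxolane is also the thermodynamic sink.
- Helpers: a tosylate on ring A (activates the aldehyde for the aldol, later keeps the second benzylic oxygen from ionising), the C2 acetate and two silyl ethers; the tosylate and silyl ethers are removed in steps 8 and 9.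

Key step: step 7

Remark on locants and abbreviations: oxolane O1, C2, C3, C4, C5 correspond to lignan atoms O, C7, C8, C8', C9'; C9 is the CH2O carbon on C3 and C7' the carbinol carbon on C4; ring A is the aryl group on C7', ring B the aryl group on C2. Ts = 4-methylbenzenesulfonyl, TBS = tert-butyldimethylsilyl, TIPS = triisopropylsilyl.

**Step 1**
Reactants: 1 vanillin (4-hydroxy-3-methoxybenzaldehyde)
Product: 2 4-formyl-2-methoxyphenyl 4-methylbenzenesulfonate
Conditions: TsCl, Et3N, DMAP (cat.), CH2Cl2, 0 °C to rt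
Reagents that add atoms: p-toluenesulfonyl chloride, Cc1ccc(S(=O)(=O)Cl)cc1
Why: Sulfonylation of the phenol, which should make the aldehyde electrophilic enough for enamine aldol chemistry and later deactivate ring A toward benzylic ionisation; no stereocenter is formed.

**Step 2**
Reactants: 2 4-formyl-2-methoxyphenyl 4-methylbenzenesulfonate; 3 methyl 4-oxobutanoate (3 equiv)
Product: 6 (4S)-4-[(S)-hydroxy(3-methoxy-4-tosyloxyphenyl)methyl]oxolan-2-one, via aldol aldehyde 4 (not isolated), via hydroxy ester 5 (not isolated)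
Conditions: D-proline (20 mol %), DMF, 4 °C; then MeOH, NaBH4, −20 to 0 °C; aq. NH4Cl; pyridinium p-toluenesulfonate (cat.), CH2Cl2, rt
Reagents that add atoms: none
Why: Proline-catalysed direct cross-aldol reaction through a hydrogen-bonded chair-like enamine transition state, in which the E-enamine of 3 with D-proline should add to the Si face of the non-enolisable aldehyde 2 and set C8' and C7' anti as (R,S) in one C–C bond formation; NaBH4 reduction of the new aldehyde and lactonisation of the primary alcohol onto the methyl ester then fix the array as lactone 6.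

**Step 3**
Reactants: 6 (4S)-4-[(S)-hydroxy(3-methoxy-4-tosyloxyphenyl)methyl]oxolan-2-one
Product: 7 (4S)-4-[(S)-(tert-butyldimethylsilyloxy)(3-methoxy-4-tosyloxyphenyl)methyl]oxolan-2-one
Conditions: TBSOTf, 2,6-lutidine, CH2Cl2, −78 to 0 °C
Reagents that add atoms: tert-butyldimethylsilyl trifluoromethanesulfonate, CC(C)(C)[Si](C)(C)OS(=O)(=O)C(F)(F)F
Why: Silylation of the secondary benzylic alcohol with a silyl triflate and a hindered base masks O7' against the base, hydride and Lewis acid of steps 4, 5 and 7; no new stereocenter is formed.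

**Step 4**
Reactants: 7 (4S)-4-[(S)-(tert-butyldimethylsilyloxy)(3-methoxy-4-tosyloxyphenyl)methyl]oxolan-2-one
Product: 9 (3R,4S)-4-[(S)-(tert-butyldimethylsilyloxy)(3-methoxy-4-tosyloxyphenyl)methyl]-3-[(triisopropylsilyloxy)methyl]oxolan-2-one, via lithium enolate 8 (not isolated)
Conditions: LiN(iPr)2, THF, −78 °C; then (iPr)3SiOCH2Cl, DMPU, −78 to −40 °C
Reagents that add atoms: (triisopropylsiloxy)methyl chloride, ClCO[Si](C(C)C)(C(C)C)C(C)C
Why: Alkylation of a lactone lithium enolate with an α-chloro ether (SN2), in which the electrophile should enter anti to the bulky C4 side chain, giving the 3,4-trans lactone and setting C8 as (R) with the hydroxymethyl carbon already silyl-protected.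

**Step 5**
Reactants: 9 (3R,4S)-4-[(S)-(tert-butyldimethylsilyloxy)(3-methoxy-4-tosyloxyphenyl)methyl]-3-[(triisopropylsilyloxy)methyl]oxolan-2-one
Product: 11 (3R,4S)-4-[(S)-(tert-butyldimethylsilyloxy)(3-methoxy-4-tosyloxyphenyl)methyl]-3-[(triisopropylsilyloxy)methyl]oxolan-2-yl acetate (both C2 epimers), via aluminium hemiacetal 10 (not isolated)
Conditions: iBu2AlH, CH2Cl2, −78 °C; then pyridine, DMAP, Ac2O, −78 to 0 °C
Reagents that add atoms: acetic anhydride, CC(=O)OC(C)=O
Why: Reductive acetylation of a lactone, in which iBu2AlH should add once to the carbonyl at −78 °C and the tetrahedral aluminium hemiacetal is acetylated before it can collapse, leaving C2 at the aldehyde oxidation level as an ionisable acetate; the anomeric center is formed as a mixture that is erased in step 7.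

**Step 6**
Reactants: 12 2-methoxy-4-(4,4,5,5-tetramethyl-1,3,2-dioxaborolan-2-yl)phenol
Product: 13 potassium trifluoro(4-hydroxy-3-methoxyphenyl)borate
Conditions: KHF2 (aq.), MeOH, rt
Reagents that add atoms: potassium hydrogen difluoride, [K+].[F-].F
Why: Conversion of a pinacol boronate into its trifluoroborate salt, which fixes the nucleophilic site of guaiacol at the carbon para to the hydroxyl; no stereocenter is formed.

**Step 7**
Reactants: 11 (3R,4S)-4-[(S)-(tert-butyldimethylsilyloxy)(3-methoxy-4-tosyloxyphenyl)methyl]-3-[(triisopropylsilyloxy)methyl]oxolan-2-yl acetate; 13 potassium trifluoro(4-hydroxy-3-methoxyphenyl)borate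
Product: 15 (2S,3R,4S)-2-(4-hydroxy-3-methoxyphenyl)-4-[(S)-(tert-butyldimethylsilyloxy)(3-methoxy-4-tosyloxyphenyl)methyl]-3-[(triisopropylsilyloxy)methyl]oxolane, via oxocarbenium ion 14 (not isolated)
Conditions: BF3·OEt2, CH2Cl2/MeCN, −40 to −10 °C
Reagents that add atoms: none
Why: BF3·OEt2 ionises the anomeric acetate of 11 to the five-membered oxocarbenium ion 14, whose cationic C2 is stabilised by the lone pair of ring oxygen O1, and turns 13 into an aryl fluoroborane whose boron-bearing carbon, para to the free hydroxyl, attacks C2 with loss of boron (ipso substitution). The closest known reaction type is the BF3-promoted coupling of potassium organotrifluoroborates with O,O-acetals and glycosyl donors, a Friedel–Crafts-type C-aryl glycosylation. No ring is closed in the productive event, the oxolane being carried in from the lactone; if the new benzylic C2–O1 bond ionises under the Lewis acid it should reclose by 5-exo-trig attack of O1 on the quinone-methide-like cation. The new stereocenter C2 (C7) is controlled by the adjacent C3 CH2OTIPS group, anti to which the aryl group should enter, and the same (2S) all-trans isomer is the thermodynamic sink of that reversible ionisation, which the free para hydroxyl of ring B permits. The step needs site selectivity on the arene, secured by the position of boron, and chemoselectivity between the two benzylic oxygens, secured by the electron-poor tosyloxy ring A that should keep C7'–OTBS from ionising. Attack of the phenol oxygen on 14 would only give an aryl acetal that re-ionises under the same conditions.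

**Step 8**
Reactants: 15 (2S,3R,4S)-2-(4-hydroxy-3-methoxyphenyl)-4-[(S)-(tert-butyldimethylsilyloxy)(3-methoxy-4-tosyloxyphenyl)methyl]-3-[(triisopropylsilyloxy)methyl]oxolane
Product: 16 (2S,3R,4S)-2-(4-hydroxy-3-methoxyphenyl)-4-[(S)-(tert-butyldimethylsilyloxy)(4-hydroxy-3-methoxyphenyl)methyl]-3-[(triisopropylsilyloxy)methyl]oxolane
Conditions: Mg turnings, MeOH, 0 °C to rt
Reagents that add atoms: none
Why: Single-electron reductive S–O cleavage of an aryl sulfonate by Mg in MeOH should free the ring A phenol without acid while both alkyl silyl ethers stay in place; no stereocenter is touched.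

**Step 9**
Reactants: 16 (2S,3R,4S)-2-(4-hydroxy-3-methoxyphenyl)-4-[(S)-(tert-butyldimethylsilyloxy)(4-hydroxy-3-methoxyphenyl)methyl]-3-[(triisopropylsilyloxy)methyl]oxolane
Product: 17 4-[(2S,3R,4S)-4-[(S)-hydroxy(4-hydroxy-3-methoxyphenyl)methyl]-3-(hydroxymethyl)oxolan-2-yl]-2-methoxyphenol (target)
Conditions: Bu4NF, AcOH, THF, 0 °C to rt
Reagents that add atoms: none
Why: Fluoride-mediated cleavage of both silyl ethers, buffered with AcOH so that neither p-hydroxybenzylic C–O bond meets strong acid or base, should release the target with all four stereocenters as set.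

**Compound list**
1 | vanillin (4-hydroxy-3-methoxybenzaldehyde) | COc1cc(C=O)ccc1O | starting material
2 | 4-formyl-2-methoxyphenyl 4-methylbenzenesulfonate | COc1cc(C=O)ccc1OS(=O)(=O)c1ccc(C)cc1 | intermediate
3 | methyl 4-oxobutanoate | COC(=O)CCC=O | starting material
4 | methyl (3R,4S)-3-formyl-4-hydroxy-4-(3-methoxy-4-tosyloxyphenyl)butanoate (aldol aldehyde, not isolated) | COc1cc([C@@H](O)[C@H](C=O)CC(=O)OC)ccc1OS(=O)(=O)c1ccc(C)cc1 | intermediate
5 | methyl (3S,4S)-4-hydroxy-3-(hydroxymethyl)-4-(3-methoxy-4-tosyloxyphenyl)butanoate (hydroxy ester, not isolated) | COc1cc([C@@H](O)[C@H](CO)CC(=O)OC)ccc1OS(=O)(=O)c1ccc(C)cc1 | intermediate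
6 | (4S)-4-[(S)-hydroxy(3-methoxy-4-tosyloxyphenyl)methyl]oxolan-2-one | COc1cc([C@@H](O)[C@@H]2COC(=O)C2)ccc1OS(=O)(=O)c1ccc(C)cc1 | intermediate
7 | (4S)-4-[(S)-(tert-butyldimethylsilyloxy)(3-methoxy-4-tosyloxyphenyl)methyl]oxolan-2-one | COc1cc([C@@H](O[Si](C)(C)C(C)(C)C)[C@@H]2COC(=O)C2)ccc1OS(=O)(=O)c1ccc(C)cc1 | intermediate
8 | lithium enolate of 7 (not isolated) | COc1cc([C@@H](O[Si](C)(C)C(C)(C)C)[C@@H]2COC(O[Li])=C2)ccc1OS(=O)(=O)c1ccc(C)cc1 | intermediate
9 | (3R,4S)-4-[(S)-(tert-butyldimethylsilyloxy)(3-methoxy-4-tosyloxyphenyl)methyl]-3-[(triisopropylsilyloxy)methyl]oxolan-2-one | COc1cc([C@@H](O[Si](C)(C)C(C)(C)C)[C@@H]2COC(=O)[C@H]2CO[Si](C(C)C)(C(C)C)C(C)C)ccc1OS(=O)(=O)c1ccc(C)cc1 | intermediate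
10 | diisobutylaluminium hemiacetal of 9 (C2 configuration not defined, not isolated) | COc1cc([C@@H](O[Si](C)(C)C(C)(C)C)[C@@H]2COC(O[Al](CC(C)C)CC(C)C)[C@H]2CO[Si](C(C)C)(C(C)C)C(C)C)ccc1OS(=O)(=O)c1ccc(C)cc1 | intermediate
11 | (3R,4S)-4-[(S)-(tert-butyldimethylsilyloxy)(3-methoxy-4-tosyloxyphenyl)methyl]-3-[(triisopropylsilyloxy)methyl]oxolan-2-yl acetate (both C2 epimers) | COc1cc([C@@H](O[Si](C)(C)C(C)(C)C)[C@@H]2COC(OC(C)=O)[C@H]2CO[Si](C(C)C)(C(C)C)C(C)C)ccc1OS(=O)(=O)c1ccc(C)cc1 | intermediate
12 | 2-methoxy-4-(4,4,5,5-tetramethyl-1,3,2-dioxaborolan-2-yl)phenol | COc1cc(B2OC(C)(C)C(C)(C)O2)ccc1O | starting material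
13 | potassium trifluoro(4-hydroxy-3-methoxyphenyl)borate | COc1cc([B-](F)(F)F)ccc1O.[K+] | intermediate
14 | oxocarbenium ion from 11 (C2 cationic, 3R,4S; not isolated) | COc1cc([C@@H](O[Si](C)(C)C(C)(C)C)[C@@H]2C[O+]=C[C@H]2CO[Si](C(C)C)(C(C)C)C(C)C)ccc1OS(=O)(=O)c1ccc(C)cc1 | intermediate
15 | (2S,3R,4S)-2-(4-hydroxy-3-methoxyphenyl)-4-[(S)-(tert-butyldimethylsilyloxy)(3-methoxy-4-tosyloxyphenyl)methyl]-3-[(triisopropylsilyloxy)methyl]oxolane | COc1cc([C@@H](O[Si](C)(C)C(C)(C)C)[C@@H]2CO[C@H](c3ccc(O)c(OC)c3)[C@H]2CO[Si](C(C)C)(C(C)C)C(C)C)ccc1OS(=O)(=O)c1ccc(C)cc1 | intermediate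
16 | (2S,3R,4S)-2-(4-hydroxy-3-methoxyphenyl)-4-[(S)-(tert-butyldimethylsilyloxy)(4-hydroxy-3-methoxyphenyl)methyl]-3-[(triisopropylsilyloxy)methyl]oxolane | COc1cc([C@@H](O[Si](C)(C)C(C)(C)C)[C@@H]2CO[C@H](c3ccc(O)c(OC)c3)[C@H]2CO[Si](C(C)C)(C(C)C)C(C)C)ccc1O | intermediate
17 | 4-[(2S,3R,4S)-4-[(S)-hydroxy(4-hydroxy-3-methoxyphenyl)methyl]-3-(hydroxymethyl)oxolan-2-yl]-2-methoxyphenol | COc1cc([C@@H](O)[C@@H]2CO[C@H](c3ccc(O)c(OC)c3)[C@H]2CO)ccc1O | target

**Step count:** 9 steps in total; the longest linear sequence is 8 steps (steps 1 to 5 and 7 to 9, from vanillin).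

**Steps most likely to fail**

Step 7. The arylation may suffer from poor facial selectivity at C2 if equilibration is slow, from loss of a silyl ether in the fluoroborane medium followed by capture of the cation by O7', or from a second arylation of the ring-opened benzylic cation. The fallback sets out from lactone 9 and comes back at 15. Purchased (4-bromo-2-methoxyphenoxy)(tert-butyl)dimethylsilane undergoes Br/Li exchange (n-BuLi, THF, −78 °C) to [4-(tert-butyldimethylsilyloxy)-3-methoxyphenyl]lithium F1. F1 should add once to the lactone carbonyl of 9 to give the cyclic hemiketal (2-aryl-2-hydroxyoxolane) F2. Ionic reduction (Et3SiH, BF3·OEt2, CH2Cl2, −78 to −20 °C) should then deliver the silyl-protected 2-aryl oxolane F3, the Lewis acid equilibrating the benzylic center to the all-trans isomer. KHF2 in MeOH should cleave only the aryl silyl ether and give 15.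

Step 2. The enamine addition may be slow relative to self-aldol of the donor, the anti selectivity may erode, the aldol may dehydrate before reduction, or lactonisation may occur through the secondary hydroxyl. The fallback sets out from aldehyde 2 and comes back at 6. (4S)-4-Benzyl-1,3-oxazolidin-2-one is acylated with 4-methoxy-4-oxobutanoic acid (pivaloyl chloride, Et3N, LiCl) to methyl 4-[(4S)-4-benzyl-2-oxo-1,3-oxazolidin-3-yl]-4-oxobutanoate F4. A magnesium-halide-catalysed anti-aldol of this auxiliary imide with 2 (MgCl2 cat., Et3N, Me3SiCl, EtOAc, rt) should give the O-trimethylsilyl anti-aldol imide F5; the (S) auxiliary is chosen on the chelated-enolate model so that the same (7'S,8'R) array results. LiBH4 (THF, MeOH, 0 °C) should remove the auxiliary reductively, and the primary alkoxide should close onto the methyl ester to give the O-trimethylsilyl lactone F6. Mild acid methanolysis (citric acid, MeOH) gives 6.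

Step 4. The enolate may be O-alkylated, may take up the silyl group, or may react incompletely at the hindered α-carbon. The fallback sets out from lactone 7 and comes back at 9. Enolate 8 is treated with gaseous formaldehyde (from cracked paraformaldehyde, THF, −78 to −40 °C) in an aldol reaction that should give the trans hydroxymethyl lactone (3R,4S)-4-[(S)-(tert-butyldimethylsilyloxy)(3-methoxy-4-tosyloxyphenyl)methyl]-3-(hydroxymethyl)oxolan-2-one F7. Silylation of F7 (TIPSCl, imidazole, DMF) gives 9.

**Further compounds**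
F1 | step 7 | [4-(tert-butyldimethylsilyloxy)-3-methoxyphenyl]lithium | COc1cc([Li])ccc1O[Si](C)(C)C(C)(C)C
F2 | step 7 | (3R,4S)-2-[4-(tert-butyldimethylsilyloxy)-3-methoxyphenyl]-4-[(S)-(tert-butyldimethylsilyloxy)(3-methoxy-4-tosyloxyphenyl)methyl]-3-[(triisopropylsilyloxy)methyl]oxolan-2-ol (C2 configuration not defined) | COc1cc([C@@H](O[Si](C)(C)C(C)(C)C)[C@@H]2COC(O)(c3ccc(O[Si](C)(C)C(C)(C)C)c(OC)c3)[C@H]2CO[Si](C(C)C)(C(C)C)C(C)C)ccc1OS(=O)(=O)c1ccc(C)cc1
F3 | step 7 | (2S,3R,4S)-2-[4-(tert-butyldimethylsilyloxy)-3-methoxyphenyl]-4-[(S)-(tert-butyldimethylsilyloxy)(3-methoxy-4-tosyloxyphenyl)methyl]-3-[(triisopropylsilyloxy)methyl]oxolane | COc1cc([C@@H](O[Si](C)(C)C(C)(C)C)[C@@H]2CO[C@H](c3ccc(O[Si](C)(C)C(C)(C)C)c(OC)c3)[C@H]2CO[Si](C(C)C)(C(C)C)C(C)C)ccc1OS(=O)(=O)c1ccc(C)cc1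
F4 | step 2 | methyl 4-[(4S)-4-benzyl-2-oxo-1,3-oxazolidin-3-yl]-4-oxobutanoate | COC(=O)CCC(=O)N1[C@@H](Cc2ccccc2)COC1=O
F5 | step 2 | O-trimethylsilyl anti-aldol imide from F4 and 2 | COc1cc([C@@H](O[Si](C)(C)C)[C@@H](CC(=O)OC)C(=O)N2[C@@H](Cc3ccccc3)COC2=O)ccc1OS(=O)(=O)c1ccc(C)cc1
F6 | step 2 | (4S)-4-[(S)-(trimethylsilyloxy)(3-methoxy-4-tosyloxyphenyl)methyl]oxolan-2-one | COc1cc([C@@H](O[Si](C)(C)C)[C@@H]2COC(=O)C2)ccc1OS(=O)(=O)c1ccc(C)cc1
F7 | step 4 | (3R,4S)-4-[(S)-(tert-butyldimethylsilyloxy)(3-methoxy-4-tosyloxyphenyl)methyl]-3-(hydroxymethyl)oxolan-2-one | COc1cc([C@@H](O[Si](C)(C)C(C)(C)C)[C@@H]2COC(=O)[C@H]2CO)ccc1OS(=O)(=O)c1ccc(C)cc1
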